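**Assumption:** (R)-2-(4-bromophenyl)oxirane (≥98% ee) is taken as a catalogue chiral building block. It is the only source of chirality in the route.

## Retrosynthetic overview

1. Target ⇐ 7-O-TIPS, C4-dithiane-masked flavan. The masked ketone cannot ring-open to a chalcone, so C2 is configurationally safe during B-ring work.
2. Chromene ring ⇐ aryl 1,1-dimethylpropargyl ether by propargyl Claisen / [1,5]-H shift / oxa-6π electrocyclization. Prenyl group ⇐ aromatic Claisen of a 1,1-dimethylallyl ether. Phenol ⇐ ArBr.
3. Pyran C-ring ⇐ intramolecular Mitsunobu etherification of an (S)-benzylic alcohol, with inversion to (R).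
4. C3–C4 bond ⇐ dianion of an A-ring aryl dithiane opening (R)-4-bromostyrene oxide at CH2, so the purchased stereocentre is carried in untouched.
5. Ring order: A and B rings bought; C-ring (Mitsunobu); chromene ring last (pericyclic cascade).

## Route

**Step 1**
Reactants: 1, 2,4-dihydroxybenzaldehyde
Product: 3, 2-hydroxy-4-(triisopropylsilyloxy)benzaldehyde
Conditions: TIPSCl (1.05 equiv), imidazole, CH2Cl2, 0 °C → rt
Reagents that add atoms: 2, triisopropylsilyl chloride, CC(C)[Si](Cl)(C(C)C)C(C)C
Why: Selective silylation of the 4-OH, because the 2-OH is hydrogen-bonded to the aldehyde and much less nucleophilic.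

**Step 2**
Reactants: 3
Product: 5, 2-(1,3-dithian-2-yl)-5-(triisopropylsilyloxy)phenol
Conditions: HS(CH2)3SH, BF3·OEt2, CH2Cl2, 0 °C
Reagents that add atoms: 4, propane-1,3-dithiol, SCCCS
Why: Lewis-acid dithioacetalization gives the Corey–Seebach acyl-anion precursor; the aryl TIPS ether tolerates brief BF3 exposure at 0 °C.

**Step 3**
Reactants: 5; 6, (R)-2-(4-bromophenyl)oxirane
Product: 7, (S)-1-(4-bromophenyl)-2-{2-[2-hydroxy-4-(triisopropylsilyloxy)phenyl]-1,3-dithian-2-yl}ethan-1-ol
Conditions: n-BuLi (2.1 equiv), THF, −78 → −20 °C; then 6, −78 °C → rt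
Reagents that add atoms: none
Why: Corey–Seebach umpolung: the phenoxide/dithianyl dianion opens the epoxide at the terminal CH2, so the benzylic C–O stereocentre is untouched (the R → S label change is only a CIP priority switch), and the stabilised anion does not exchange with ArBr.

**Step 4**
Reactants: 7
Product: 8, (R)-2-(4-bromophenyl)-7-(triisopropylsilyloxy)spiro[chromane-4,2'-[1,3]dithiane]
Conditions: PPh3, DIAD, THF (0.02 M), 0 °C → rt
Reagents that add atoms: none
Why: Intramolecular Mitsunobu etherification closes the six-membered ring by SN2 with clean inversion (S → R); the electron-poor 4-bromophenyl group suppresses SN1 leakage.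

**Step 5** (one flask, two stages)
Reactants: 8
Product: 10, (R)-4-[7-(triisopropylsilyloxy)spiro[chromane-4,2'-[1,3]dithian]-2-yl]phenol
Conditions: B2pin2, Pd(dppf)Cl2, KOAc, dioxane, 85 °C; then 30% H2O2, 1 M NaOH, THF, 0 °C, 20 min
Reagents that add atoms: 9, hydrogen peroxide, OO
Why: Miyaura borylation followed by ipso-oxidation of the aryl boronate; cold basic peroxide (nucleophilic HOO⁻) oxidises C–B much faster than the thioacetal, and the short, cold exposure avoids quinone-methide opening at C2.

**Step 6** (reagent arm)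
Reactants: 11, 2-methylbut-3-en-2-ol; 12, di-tert-butyl dicarbonate
Product: 13, tert-butyl (2-methylbut-3-en-2-yl) carbonate
Conditions: n-BuLi, THF, 0 °C; then Boc2O, 0 °C → rt
Reagents that add atoms: 12, di-tert-butyl dicarbonate, CC(C)(C)OC(=O)OC(=O)OC(C)(C)C
Why: Simple acylation of the lithium alkoxide gives the allyl carbonate needed for Pd-mediated tert-prenylation.

**Step 7**
Reactants: 10; 13
Product: 14, (R)-2-[4-(2-methylbut-3-en-2-yloxy)phenyl]-7-(triisopropylsilyloxy)spiro[chromane-4,2'-[1,3]dithiane]
Conditions: Pd(PPh3)4 (5 mol%), THF, 0–4 °C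
Reagents that add atoms: 13, tert-butyl (2-methylbut-3-en-2-yl) carbonate, C=CC(C)(C)OC(=O)OC(C)(C)C
Why: Tsuji–Trost O-allylation; under kinetic control the phenoxide attacks the more substituted terminus of the 1,1-dimethyl-π-allyl Pd complex, giving the tertiary ether under neutral, cold conditions.

**Step 8**
Reactants: 14
Product: 15, (R)-2-(3-methylbut-2-en-1-yl)-4-[7-(triisopropylsilyloxy)spiro[chromane-4,2'-[1,3]dithian]-2-yl]phenol
Conditions: xylenes, 130 °C (degassed)
Reagents that add atoms: none
Why: Aromatic Claisen [3,3]-sigmatropic rearrangement of the 1,1-dimethylallyl ether delivers the prenyl group to the ortho carbon; the two ortho positions are equivalent and the para position is blocked, so one product forms.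

**Step 9**
Reactants: 15; 16, 3-chloro-3-methylbut-1-yne
Product: 17, (R)-2-[4-(2-methylbut-3-yn-2-yloxy)-3-(3-methylbut-2-en-1-yl)phenyl]-7-(triisopropylsilyloxy)spiro[chromane-4,2'-[1,3]dithiane]
Conditions: DBU, CuCl2·2H2O (1 mol%), MeCN, 0 °C → rt
Reagents that add atoms: 16, 3-chloro-3-methylbut-1-yne, C#CC(C)(C)Cl
Why: Copper-catalysed propargylic etherification (Godfrey conditions) works on ortho-substituted phenols at 0 °C, which keeps the 4'-phenoxide from prolonged heating.

**Step 10** (key step)
Reactants: 17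
Product: 18, (R)-2-[2,2-dimethyl-8-(3-methylbut-2-en-1-yl)-2H-chromen-6-yl]-7-(triisopropylsilyloxy)spiro[chromane-4,2'-[1,3]dithiane]
Conditions: o-xylene, 140 °C (sealed, cat. BHT)
Reagents that add atoms: none
Why: Propargyl Claisen [3,3] rearrangement to the free ortho carbon, enolisation, [1,5]-H shift to the o-quinone methide and oxa-6π electrocyclization build the 2,2-dimethylchromene under neutral conditions; migration to the prenylated ortho carbon is reversible and unproductive.

**Step 11**
Reactants: 18
Product: 20, (R)-7-O-triisopropylsilyl-ent-abyssinone III [(R)-2-(2,2-dimethyl-8-prenyl-2H-chromen-6-yl)-7-(triisopropylsilyloxy)chroman-4-one]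
Conditions: MeI, CaCO3, MeCN/H2O (9:1), 45 °C
Reagents that add atoms: 19, water, O
Why: Alkylative dithiane hydrolysis (S-methylation, then hydrolysis of the aryl-stabilised thionium) leaves the chromene and prenyl alkenes alone and is close to neutral, so the new flavanone does not racemise.

**Step 12**
Reactants: 20
Product: 21, ent-abyssinone III, (R)-configured at C2
Conditions: TBAF/AcOH (1:1), THF, 0 °C
Reagents that add atoms: none
Why: Buffered fluoride desilylation of the activated (para-acyl) aryl silyl ether avoids the free base that would racemise the flavanone by retro-oxa-Michael opening.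

## Compound list

1 | 2,4-dihydroxybenzaldehyde | O=Cc1ccc(O)cc1O | starting material
2 | triisopropylsilyl chloride | CC(C)[Si](Cl)(C(C)C)C(C)C | starting material (reagent)
3 | 2-hydroxy-4-(triisopropylsilyloxy)benzaldehyde | O=Cc1ccc(O[Si](C(C)C)(C(C)C)C(C)C)cc1O | intermediate
4 | propane-1,3-dithiol | SCCCS | starting material (reagent)
5 | 2-(1,3-dithian-2-yl)-5-(triisopropylsilyloxy)phenol | Oc1cc(O[Si](C(C)C)(C(C)C)C(C)C)ccc1C1SCCCS1 | intermediate
6 | (R)-2-(4-bromophenyl)oxirane | Brc1ccc(cc1)[C@@H]1CO1 | starting material (chiral)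
7 | (S)-1-(4-bromophenyl)-2-{2-[2-hydroxy-4-(TIPSO)phenyl]-1,3-dithian-2-yl}ethan-1-ol | Brc1ccc(cc1)[C@@H](O)CC1(SCCCS1)c1ccc(O[Si](C(C)C)(C(C)C)C(C)C)cc1O | intermediate
8 | (R)-2-(4-bromophenyl)-7-(TIPSO)spiro[chromane-4,2'-[1,3]dithiane] | Brc1ccc(cc1)[C@H]1CC2(SCCCS2)c2ccc(O[Si](C(C)C)(C(C)C)C(C)C)cc2O1 | intermediate
9 | hydrogen peroxide | OO | starting material (reagent)
10 | (R)-4-[7-(TIPSO)spiro[chromane-4,2'-[1,3]dithian]-2-yl]phenol | Oc1ccc(cc1)[C@H]1CC2(SCCCS2)c2ccc(O[Si](C(C)C)(C(C)C)C(C)C)cc2O1 | intermediate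
11 | 2-methylbut-3-en-2-ol | C=CC(C)(C)O | starting material
12 | di-tert-butyl dicarbonate | CC(C)(C)OC(=O)OC(=O)OC(C)(C)C | starting material (reagent)
13 | tert-butyl (2-methylbut-3-en-2-yl) carbonate | C=CC(C)(C)OC(=O)OC(C)(C)C | intermediate
14 | (R)-2-[4-(2-methylbut-3-en-2-yloxy)phenyl]-7-(TIPSO)spiro[chromane-4,2'-[1,3]dithiane] | C=CC(C)(C)Oc1ccc(cc1)[C@H]1CC2(SCCCS2)c2ccc(O[Si](C(C)C)(C(C)C)C(C)C)cc2O1 | intermediate
15 | (R)-2-prenyl-4-[7-(TIPSO)spiro[chromane-4,2'-[1,3]dithian]-2-yl]phenol | CC(C)=CCc1cc(ccc1O)[C@H]1CC2(SCCCS2)c2ccc(O[Si](C(C)C)(C(C)C)C(C)C)cc2O1 | intermediate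
16 | 3-chloro-3-methylbut-1-yne | C#CC(C)(C)Cl | starting material (reagent)
17 | (R)-2-[4-(2-methylbut-3-yn-2-yloxy)-3-prenylphenyl]-7-(TIPSO)spiro[chromane-4,2'-[1,3]dithiane] | CC(C)=CCc1cc(ccc1OC(C)(C)C#C)[C@H]1CC2(SCCCS2)c2ccc(O[Si](C(C)C)(C(C)C)C(C)C)cc2O1 | intermediate
18 | (R)-2-(2,2-dimethyl-8-prenyl-2H-chromen-6-yl)-7-(TIPSO)spiro[chromane-4,2'-[1,3]dithiane] | CC(C)=CCc1cc(cc2C=CC(C)(C)Oc12)[C@H]1CC3(SCCCS3)c3ccc(O[Si](C(C)C)(C(C)C)C(C)C)cc3O1 | intermediate
19 | water | O | starting material (reagent)
20 | (R)-7-O-TIPS-ent-abyssinone III | CC(C)=CCc1cc(cc2C=CC(C)(C)Oc12)[C@H]1CC(=O)c3ccc(O[Si](C(C)C)(C(C)C)C(C)C)cc3O1 | intermediate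
21 | ent-abyssinone III, (R) | CC(C)=CCc1cc([C@H]2CC(=O)c3ccc(O)cc3O2)cc2c1OC(C)(C)C=C2 | target

## Summary

**Total steps:** 12 (11 on the main line plus one reagent preparation, step 6).
**Longest linear sequence:** 11 steps from 2,4-dihydroxybenzaldehyde (steps 1–5, 7–12); 9 steps from the chiral epoxide 6.

**Steps most likely to fail, with fallbacks:**

- **Step 3** (dianion formation and regioselective epoxide opening). Fallback: drop the acyl-anion disconnection. Open 6 with cyanide to the (S)-β-hydroxynitrile, form O1–C2 by intermolecular Mitsunobu with 3-(TIPSO)phenol (inversion), then close C4–C4a by Friedel–Crafts acylation of the derived acid. Protect the resulting flavanone as its flavan-4-ol for the B-ring work and re-oxidise at the end.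
- **Step 5** (Pd borylation and oxidation on a dithiane-containing substrate; risk of catalyst poisoning or sulfur oxidation). Fallback: bring the oxygen in from the start. Prepare the epoxide from (R)-4-hydroxymandelic acid with the phenol as its tosylate (still electron-poor for the Mitsunobu) and release the phenol with Mg/MeOH after ring closure. This removes the C–Br → C–O step at the cost of about three extra steps.
- **Step 11** (dithiane removal with chromene and prenyl alkenes present). Fallback: change the C4 mask. Hydrolyse the dithiane at stage 8 before any alkene exists, reduce to the flavan-4-ol with NaBH4 and protect it as a TBS ether (it cannot undergo retro-oxa-Michael). Run steps 5–10 on that, then finish with global desilylation and selective Dess–Martin oxidation of the benzylic C4–OH.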